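**Strategy.** The pyranone ring (O1–C2–C3–C4–C4a–C8a) is traced back to the five-membered ring of a benzofuran-3(2H)-one. C3, the single carbon that carries the B-ring between C2 and the C4 carbonyl, is inserted as one atom. An aryl(chloro)carbene from a B-ring chlorodiazirine adds to the C2=C3 bond of a 3-silyloxybenzofuran, and the chlorocyclopropane opens with loss of chloride and silyl chloride to the isoflavone. Ring expansion and union of the A- and B-ring fragments therefore occur in one operation. B-ring alkenylation, a 5-O→C6 Claisen prenylation, and asymmetric transfer hydrogenation with dynamic kinetic resolution followed by reoxidation then set (S)-C3 after all basic steps.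

Key step: step 8

Remark: C3 is (S) (CIP order C4 > C2 > aryl > H) and, as an α-aryl ketone centre, epimerises with base, so it is created only after the last basic step. Boronate 15 and tert-butyl (2-methylbut-3-en-2-yl) carbonate are taken as purchasable.

Step 1
Reactants: 1 4,6-dihydroxy-1-benzofuran-3(2H)-one
Product: 2 4-hydroxy-6-(triisopropylsilyloxy)-1-benzofuran-3(2H)-one
Conditions: TIPSCl, imidazole, DMF, 0 °C → rt
Reagents that add atoms: chlorotriisopropylsilane CC(C)[Si](Cl)(C(C)C)C(C)C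
Why: Silyl ether formation; the 6-OH is the acidic, unhindered phenol, whereas the 4-OH is held in a hydrogen bond to the C3 carbonyl, so monosilylation at O6 should be selective.

Step 2
Reactants: 2 4-hydroxy-6-(triisopropylsilyloxy)-1-benzofuran-3(2H)-one
Product: 3 3,4-bis(trimethylsilyloxy)-6-(triisopropylsilyloxy)-1-benzofuran
Conditions: TMSOTf, Et3N, CH2Cl2, 0 °C; pentane, filtration, used crude
Reagents that add atoms: trimethylsilyl trifluoromethanesulfonate C[Si](C)(C)OS(=O)(=O)C(F)(F)F
Why: Soft enolisation–silylation (silyl enol ether formation) caps the 4-OH and traps the enol of the coumaranone, which is favoured because the product is an aromatic benzofuran.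

Step 3
Reactants: 4 2-bromobenzene-1,3-diol
Product: 5 2-bromo-3-(triisopropylsilyloxy)phenol
Conditions: TIPSCl (1 equiv), imidazole, DMF, 0 °C
Reagents that add atoms: chlorotriisopropylsilane CC(C)[Si](Cl)(C(C)C)C(C)C
Why: Statistical monosilylation of a symmetric diol; both hydroxyls are equivalent, so no regiochemical question arises and the bis-silyl ether is separated and recycled.

Step 4
Reactants: 5 2-bromo-3-(triisopropylsilyloxy)phenol
Product: 6 2-bromo-6-iodo-3-(triisopropylsilyloxy)phenol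
Conditions: I2, NaHCO3, THF/H2O, 0 °C
Reagents that add atoms: iodine II
Why: Electrophilic aromatic iodination of the phenoxide should occur at C6, ortho to the phenoxide oxygen and para to the silyloxy group, because C2 is blocked by bromine and C4 is shielded by the adjacent TIPS ether.

Step 5
Reactants: 6 2-bromo-6-iodo-3-(triisopropylsilyloxy)phenol
Product: 7 (2-bromo-4-iodo-3-methoxyphenoxy)triisopropylsilane
Conditions: MeI, K2CO3, acetone, 50 °C
Reagents that add atoms: iodomethane CI
Why: Williamson ether synthesis; the phenol flanked by two halogens is acidic and should be methylated under mild carbonate conditions that leave the aryl TIPS ether intact.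

Step 6
Reactants: 7 (2-bromo-4-iodo-3-methoxyphenoxy)triisopropylsilane
Product: 10 3-bromo-2-methoxy-4-(triisopropylsilyloxy)benzamidine hydrochloride, via aryllithium 8 (not isolated), via lithium bis(silyl)amidinate 9 (not isolated)
Conditions: n-BuLi, THF, −78 °C; Me3SiN=C=NSiMe3, −78 °C → rt; then HCl (Et2O), MeOH, 0 °C
Reagents that add atoms: N,N'-bis(trimethylsilyl)carbodiimide C[Si](C)(C)N=C=N[Si](C)(C)C; hydrogen chloride Cl
Why: Iodine–lithium exchange is much faster than bromine–lithium exchange, the aryllithium adds to the carbodiimide to give the N,N'-bis(silyl)amidinate (the species also formed from nitriles and LiHMDS), and methanolic HCl desilylates it to the amidinium chloride.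

Step 7
Reactants: 10 3-bromo-2-methoxy-4-(triisopropylsilyloxy)benzamidine hydrochloride
Product: 11 3-[3-bromo-2-methoxy-4-(triisopropylsilyloxy)phenyl]-3-chloro-3H-diazirine
Conditions: aq. NaOCl, LiCl, DMSO, 0 °C → rt; used cold without purification beyond extraction
Reagents that add atoms: sodium hypochlorite [Na+].[O-]Cl
Why: Graham oxidation of an amidine to the 3-chloro-3H-diazirine through N-chlorination, N–N bond formation and return of chloride to carbon.

Step 8
Reactants: 3 3,4-bis(trimethylsilyloxy)-6-(triisopropylsilyloxy)-1-benzofuran; 11 3-[3-bromo-2-methoxy-4-(triisopropylsilyloxy)phenyl]-3-chloro-3H-diazirine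
Product: 14 3-[3-bromo-2-methoxy-4-(triisopropylsilyloxy)phenyl]-5-hydroxy-7-(triisopropylsilyloxy)-4H-chromen-4-one, via chlorocyclopropane adduct 12 (not isolated), via 5-O-trimethylsilyl isoflavone 13 (not isolated)
Conditions: 3 (2 equiv), slow addition of 11, Na2CO3, MeCN, 55 °C; then MeOH, citric acid, rt
Reagents that add atoms: none
Why: Proposed new method: thermolysis of diazirine 11 releases the singlet aryl(chloro)carbene, which adds [2+1] to the electron-rich enol-ether bond C2=C3 of 3 to give chlorocyclopropane 12; disrotatory 2π-electrocyclic opening of the shared C2–C3 σ-bond with departure of chloride gives a 4-silyloxybenzopyrylium ion, which chloride desilylates to the chromen-4-one. The closest known reactions are the Ciamician–Dennstedt carbon-atom insertion of aryl chlorodiazirines into indoles and pyrroles and the dihalocarbene ring expansion of cyclic silyl enol ethers to α-halo enones. The six-membered ring is not closed by a cyclisation: it forms by [2+1] cycloaddition onto the five-membered ring followed by cleavage of the bond common to the three- and five-membered rings, so the carbene carbon becomes C3 between C2 and C4 and brings the B-ring with it. No stereocentre survives the step (the cyclopropane centres become sp2), and C3 is set in step 12. The step needs attack on the silyl enol ether in preference to the arene rings and to unimolecular decay of the carbene (azine formation, insertion into the ortho-methoxy C–H); the excess of the strongly nucleophilic C2=C3 bond of 3 and slow addition of 11 should secure this, the aryl group should sit exo so that chloride is endo as the ring opening requires, and the silyl groups mask every O–H.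

Step 9
Reactants: 14 3-[3-bromo-2-methoxy-4-(triisopropylsilyloxy)phenyl]-5-hydroxy-7-(triisopropylsilyloxy)-4H-chromen-4-one; 15 (E)-4,4,5,5-tetramethyl-2-(3-methylbut-1-en-1-yl)-1,3,2-dioxaborolane
Product: 16 5-hydroxy-3-{2-methoxy-3-[(E)-3-methylbut-1-en-1-yl]-4-(triisopropylsilyloxy)phenyl}-7-(triisopropylsilyloxy)-4H-chromen-4-one
Conditions: Pd(OAc)2, SPhos, K3PO4, PhMe/H2O (10:1), 80 °C
Reagents that add atoms: none
Why: Suzuki–Miyaura coupling; a dialkylbiarylphosphine ligand is chosen for the doubly ortho-substituted aryl bromide, and the E geometry of the alkenylboronate is retained.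

Step 10
Reactants: 16 5-hydroxy-3-{2-methoxy-3-[(E)-3-methylbut-1-en-1-yl]-4-(triisopropylsilyloxy)phenyl}-7-(triisopropylsilyloxy)-4H-chromen-4-one
Product: 17 3-{2-methoxy-3-[(E)-3-methylbut-1-en-1-yl]-4-(triisopropylsilyloxy)phenyl}-5-[(2-methylbut-3-en-2-yl)oxy]-7-(triisopropylsilyloxy)-4H-chromen-4-one
Conditions: tert-butyl (2-methylbut-3-en-2-yl) carbonate, Pd(PPh3)4 (cat.), THF, 0 °C → rt
Reagents that add atoms: tert-butyl (2-methylbut-3-en-2-yl) carbonate C=CC(C)(C)OC(=O)OC(C)(C)C
Why: Tsuji–Trost O-allylation; the phenoxide formed by the liberated tert-butoxide should attack the more substituted terminus of the 1,1-dimethyl-π-allylpalladium complex under kinetic control to give the tertiary (reverse-prenyl) ether, and only the 5-OH is free.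

Step 11
Reactants: 17 3-{2-methoxy-3-[(E)-3-methylbut-1-en-1-yl]-4-(triisopropylsilyloxy)phenyl}-5-[(2-methylbut-3-en-2-yl)oxy]-7-(triisopropylsilyloxy)-4H-chromen-4-one
Product: 19 5-(tert-butyldimethylsilyloxy)-3-{2-methoxy-3-[(E)-3-methylbut-1-en-1-yl]-4-(triisopropylsilyloxy)phenyl}-6-(3-methylbut-2-en-1-yl)-7-(triisopropylsilyloxy)-4H-chromen-4-one, via 5-hydroxy-6-prenyl isoflavone 18 (not isolated)
Conditions: PhMe, 110 °C; then 2,6-lutidine, TBSOTf, 0 °C
Reagents that add atoms: tert-butyldimethylsilyl trifluoromethanesulfonate CC(C)(C)[Si](C)(C)OS(=O)(=O)C(F)(F)F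
Why: Aromatic Claisen rearrangement; the [3,3] shift from O5 can only reach C6, the sole free ortho position, and inverts the allyl unit so that the 1,1-dimethylallyl ether delivers the linear 3-methylbut-2-enyl group, after which the freed hydrogen-bonded 5-OH is silylated in the same flask to unmask the C4 carbonyl for reduction.

Step 12
Reactants: 19 5-(tert-butyldimethylsilyloxy)-3-{2-methoxy-3-[(E)-3-methylbut-1-en-1-yl]-4-(triisopropylsilyloxy)phenyl}-6-(3-methylbut-2-en-1-yl)-7-(triisopropylsilyloxy)-4H-chromen-4-one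
Product: 21 (3S,4S)-5-(tert-butyldimethylsilyloxy)-3-{2-methoxy-3-[(E)-3-methylbut-1-en-1-yl]-4-(triisopropylsilyloxy)phenyl}-6-(3-methylbut-2-en-1-yl)-7-(triisopropylsilyloxy)chroman-4-ol (3,4-cis), via racemic isoflavanone 20 (not isolated)
Conditions: RuCl[(S,S)-TsDPEN](p-cymene) (cat.), HCO2H/Et3N (5:2), EtOAc, 40 °C
Reagents that add atoms: none
Why: Noyori–Ikariya asymmetric transfer hydrogenation with dynamic kinetic resolution; conjugate reduction gives isoflavanone 20, whose C3 epimerises through the enol under Et3N, while the (S,S)-catalyst should deliver hydride to C4 from the face anti to the 3-aryl group to give the (4S) carbinol, so the cis-(3S,4S) alcohol is expected and the isolated alkenes are untouched.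

Step 13
Reactants: 21 (3S,4S)-5-(tert-butyldimethylsilyloxy)-3-{2-methoxy-3-[(E)-3-methylbut-1-en-1-yl]-4-(triisopropylsilyloxy)phenyl}-6-(3-methylbut-2-en-1-yl)-7-(triisopropylsilyloxy)chroman-4-ol
Product: 22 (3S)-5-(tert-butyldimethylsilyloxy)-3-{2-methoxy-3-[(E)-3-methylbut-1-en-1-yl]-4-(triisopropylsilyloxy)phenyl}-6-(3-methylbut-2-en-1-yl)-7-(triisopropylsilyloxy)chroman-4-one
Conditions: Dess–Martin periodinane, solid NaHCO3, CH2Cl2, 0 °C → rt
Reagents that add atoms: none
Why: Dess–Martin oxidation under non-basic conditions should return the C4 ketone without enolisation, so the (3S) centre set in step 12 is kept.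

Step 14
Reactants: 22 (3S)-5-(tert-butyldimethylsilyloxy)-3-{2-methoxy-3-[(E)-3-methylbut-1-en-1-yl]-4-(triisopropylsilyloxy)phenyl}-6-(3-methylbut-2-en-1-yl)-7-(triisopropylsilyloxy)chroman-4-one
Product: 23 (3S)-5,7-dihydroxy-3-{4-hydroxy-2-methoxy-3-[(E)-3-methylbut-1-en-1-yl]phenyl}-6-(3-methylbut-2-en-1-yl)chroman-4-one (CNP0289142.1)
Conditions: HF·pyridine, THF, 0 °C → rt
Reagents that add atoms: none
Why: Fluoride-mediated cleavage of the three aryl silyl ethers in a mildly acidic medium, which avoids the base-induced enolisation that would racemise C3 and should leave the prenyl and styryl alkenes intact.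

**Compound list**

1 | 4,6-dihydroxy-1-benzofuran-3(2H)-one | O=C1COc2cc(O)cc(O)c12 | starting material
2 | 4-hydroxy-6-(triisopropylsilyloxy)-1-benzofuran-3(2H)-one | O=C1COc2cc(O[Si](C(C)C)(C(C)C)C(C)C)cc(O)c12 | intermediate
3 | 3,4-bis(trimethylsilyloxy)-6-(triisopropylsilyloxy)-1-benzofuran | C[Si](C)(C)Oc1coc2cc(O[Si](C(C)C)(C(C)C)C(C)C)cc(O[Si](C)(C)C)c12 | intermediate
4 | 2-bromobenzene-1,3-diol (2-bromoresorcinol) | Oc1cccc(O)c1Br | starting material
5 | 2-bromo-3-(triisopropylsilyloxy)phenol | Oc1cccc(O[Si](C(C)C)(C(C)C)C(C)C)c1Br | intermediate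
6 | 2-bromo-6-iodo-3-(triisopropylsilyloxy)phenol | Oc1c(I)ccc(O[Si](C(C)C)(C(C)C)C(C)C)c1Br | intermediate
7 | (2-bromo-4-iodo-3-methoxyphenoxy)triisopropylsilane | COc1c(I)ccc(O[Si](C(C)C)(C(C)C)C(C)C)c1Br | intermediate
8 | [3-bromo-2-methoxy-4-(triisopropylsilyloxy)phenyl]lithium | COc1c([Li])ccc(O[Si](C(C)C)(C(C)C)C(C)C)c1Br | intermediate (not isolated)
9 | lithium N,N'-bis(trimethylsilyl)-3-bromo-2-methoxy-4-(triisopropylsilyloxy)benzamidinate | COc1c(C(=N[Si](C)(C)C)N([Li])[Si](C)(C)C)ccc(O[Si](C(C)C)(C(C)C)C(C)C)c1Br | intermediate (not isolated)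
10 | 3-bromo-2-methoxy-4-(triisopropylsilyloxy)benzamidine hydrochloride | COc1c(C(N)=[NH2+])ccc(O[Si](C(C)C)(C(C)C)C(C)C)c1Br.[Cl-] | intermediate
11 | 3-[3-bromo-2-methoxy-4-(triisopropylsilyloxy)phenyl]-3-chloro-3H-diazirine | COc1c(C2(Cl)N=N2)ccc(O[Si](C(C)C)(C(C)C)C(C)C)c1Br | intermediate
12 | 1-[3-bromo-2-methoxy-4-(triisopropylsilyloxy)phenyl]-1-chloro-6,6b-bis(trimethylsilyloxy)-4-(triisopropylsilyloxy)-1a,6b-dihydro-1H-cyclopropa[b][1]benzofuran (diastereomer mixture) | C[Si](C)(C)OC12C(Oc3cc(O[Si](C(C)C)(C(C)C)C(C)C)cc(O[Si](C)(C)C)c31)C2(Cl)c1ccc(O[Si](C(C)C)(C(C)C)C(C)C)c(Br)c1OC | intermediate (not isolated)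
13 | 3-[3-bromo-2-methoxy-4-(triisopropylsilyloxy)phenyl]-7-(triisopropylsilyloxy)-5-(trimethylsilyloxy)-4H-chromen-4-one | COc1c(Br)c(O[Si](C(C)C)(C(C)C)C(C)C)ccc1C1=COc2cc(O[Si](C(C)C)(C(C)C)C(C)C)cc(O[Si](C)(C)C)c2C1=O | intermediate (not isolated)
14 | 3-[3-bromo-2-methoxy-4-(triisopropylsilyloxy)phenyl]-5-hydroxy-7-(triisopropylsilyloxy)-4H-chromen-4-one | COc1c(Br)c(O[Si](C(C)C)(C(C)C)C(C)C)ccc1C1=COc2cc(O[Si](C(C)C)(C(C)C)C(C)C)cc(O)c2C1=O | intermediate
15 | (E)-4,4,5,5-tetramethyl-2-(3-methylbut-1-en-1-yl)-1,3,2-dioxaborolane | CC(C)/C=C/B1OC(C)(C)C(C)(C)O1 | starting material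
16 | 5-hydroxy-3-{2-methoxy-3-[(E)-3-methylbut-1-en-1-yl]-4-(triisopropylsilyloxy)phenyl}-7-(triisopropylsilyloxy)-4H-chromen-4-one | COc1c(/C=C/C(C)C)c(O[Si](C(C)C)(C(C)C)C(C)C)ccc1C1=COc2cc(O[Si](C(C)C)(C(C)C)C(C)C)cc(O)c2C1=O | intermediate
17 | 3-{2-methoxy-3-[(E)-3-methylbut-1-en-1-yl]-4-(triisopropylsilyloxy)phenyl}-5-[(2-methylbut-3-en-2-yl)oxy]-7-(triisopropylsilyloxy)-4H-chromen-4-one | COc1c(/C=C/C(C)C)c(O[Si](C(C)C)(C(C)C)C(C)C)ccc1C1=COc2cc(O[Si](C(C)C)(C(C)C)C(C)C)cc(OC(C)(C)C=C)c2C1=O | intermediate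
18 | 5-hydroxy-3-{2-methoxy-3-[(E)-3-methylbut-1-en-1-yl]-4-(triisopropylsilyloxy)phenyl}-6-(3-methylbut-2-en-1-yl)-7-(triisopropylsilyloxy)-4H-chromen-4-one | COc1c(/C=C/C(C)C)c(O[Si](C(C)C)(C(C)C)C(C)C)ccc1C1=COc2cc(O[Si](C(C)C)(C(C)C)C(C)C)c(CC=C(C)C)c(O)c2C1=O | intermediate (not isolated)
19 | 5-(tert-butyldimethylsilyloxy)-3-{2-methoxy-3-[(E)-3-methylbut-1-en-1-yl]-4-(triisopropylsilyloxy)phenyl}-6-(3-methylbut-2-en-1-yl)-7-(triisopropylsilyloxy)-4H-chromen-4-one | COc1c(/C=C/C(C)C)c(O[Si](C(C)C)(C(C)C)C(C)C)ccc1C1=COc2cc(O[Si](C(C)C)(C(C)C)C(C)C)c(CC=C(C)C)c(O[Si](C)(C)C(C)(C)C)c2C1=O | intermediate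
20 | rac-5-(tert-butyldimethylsilyloxy)-3-{2-methoxy-3-[(E)-3-methylbut-1-en-1-yl]-4-(triisopropylsilyloxy)phenyl}-6-(3-methylbut-2-en-1-yl)-7-(triisopropylsilyloxy)chroman-4-one | COc1c(/C=C/C(C)C)c(O[Si](C(C)C)(C(C)C)C(C)C)ccc1C1COc2cc(O[Si](C(C)C)(C(C)C)C(C)C)c(CC=C(C)C)c(O[Si](C)(C)C(C)(C)C)c2C1=O | intermediate (not isolated)
21 | (3S,4S)-5-(tert-butyldimethylsilyloxy)-3-{2-methoxy-3-[(E)-3-methylbut-1-en-1-yl]-4-(triisopropylsilyloxy)phenyl}-6-(3-methylbut-2-en-1-yl)-7-(triisopropylsilyloxy)chroman-4-ol | COc1c([C@H]2COc3cc(O[Si](C(C)C)(C(C)C)C(C)C)c(CC=C(C)C)c(O[Si](C)(C)C(C)(C)C)c3[C@H]2O)ccc(O[Si](C(C)C)(C(C)C)C(C)C)c1/C=C/C(C)C | intermediate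
22 | (3S)-5-(tert-butyldimethylsilyloxy)-3-{2-methoxy-3-[(E)-3-methylbut-1-en-1-yl]-4-(triisopropylsilyloxy)phenyl}-6-(3-methylbut-2-en-1-yl)-7-(triisopropylsilyloxy)chroman-4-one | COc1c([C@H]2COc3cc(O[Si](C(C)C)(C(C)C)C(C)C)c(CC=C(C)C)c(O[Si](C)(C)C(C)(C)C)c3C2=O)ccc(O[Si](C(C)C)(C(C)C)C(C)C)c1/C=C/C(C)C | intermediate
23 | (3S)-5,7-dihydroxy-3-{4-hydroxy-2-methoxy-3-[(E)-3-methylbut-1-en-1-yl]phenyl}-6-(3-methylbut-2-en-1-yl)chroman-4-one | COc1c([C@H]2COc3cc(O)c(CC=C(C)C)c(O)c3C2=O)ccc(O)c1/C=C/C(C)C | target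

**Step count.** Total: 14 steps. Longest linear sequence: 12 steps (steps 3–14, from 4).

**Steps most likely to fail**

Step 8 (Proposed new method). The carbene may be lost to unimolecular pathways (azine formation, insertion into the ortho-methoxy C–H) or attack other sites before it reaches the C2=C3 bond, and a cyclopropane with exo chloride may open slowly. The fallback separates ring expansion from aryl transfer. Dibromocarbene (CHBr3, KOt-Bu, pentane, −20 °C; methanolic work-up) is added to 3; the dibromocyclopropane should open with loss of bromide and bromotrimethylsilane to 3-bromo-5-hydroxy-7-(triisopropylsilyloxy)-4H-chromen-4-one F1, the known halocarbene ring expansion of a silyl enol ether. In parallel, 7 is converted by iodine–magnesium exchange (i-PrMgCl·LiCl, −40 °C) and borylation with 2-isopropoxy-4,4,5,5-tetramethyl-1,3,2-dioxaborolane into 2-[3-bromo-2-methoxy-4-(triisopropylsilyloxy)phenyl]-4,4,5,5-tetramethyl-1,3,2-dioxaborolane F2. Suzuki–Miyaura coupling of F1 with F2 (Pd(PPh3)4, aq. Na2CO3, DME, 70 °C), in which the activated 3-bromochromone should react before the doubly ortho-substituted aryl bromide, returns to the route at 14.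

Step 10. The hydrogen-bonded 5-OH may be too weak a nucleophile, or the tertiary ether may isomerise to the linear prenyl ether by reversible ionisation on palladium. From 16, copper-catalysed propargylation with 3-chloro-3-methylbut-1-yne (CuCl2 cat., DBU, MeCN, 0 °C) should give 3-{2-methoxy-3-[(E)-3-methylbut-1-en-1-yl]-4-(triisopropylsilyloxy)phenyl}-5-[(2-methylbut-3-yn-2-yl)oxy]-7-(triisopropylsilyloxy)-4H-chromen-4-one F3. Semihydrogenation over Lindlar catalyst (H2, quinoline, EtOAc) then returns to the route at 17.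

Step 12. Hydride transfer to the C4 carbonyl next to the 5-silyloxy group may be slow, that silyl group may be lost in the acidic medium, or epimerisation at C3 may be incomplete so that the resolution is not dynamic. From 19, conjugate reduction with L-Selectride (THF, −78 °C) and O-acylation of the enolate with allyl chloroformate should give allyl 5-(tert-butyldimethylsilyloxy)-3-{2-methoxy-3-[(E)-3-methylbut-1-en-1-yl]-4-(triisopropylsilyloxy)phenyl}-6-(3-methylbut-2-en-1-yl)-7-(triisopropylsilyloxy)-2H-chromen-4-yl carbonate F4. Palladium-catalysed decarboxylative enantioselective protonation (Pd2(dba)3, t-Bu-PHOX, Meldrum's acid, dioxane, 40 °C) forms the C3–H bond under neutral conditions and returns to the route at 22, replacing steps 12 and 13. The ligand enantiomer that gives (S) must be established on a model substrate.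

**Further compounds**

F1 | step 8 | 3-bromo-5-hydroxy-7-(triisopropylsilyloxy)-4H-chromen-4-one | O=C1C(Br)=COc2cc(O[Si](C(C)C)(C(C)C)C(C)C)cc(O)c12
F2 | step 8 | 2-[3-bromo-2-methoxy-4-(triisopropylsilyloxy)phenyl]-4,4,5,5-tetramethyl-1,3,2-dioxaborolane | COc1c(B2OC(C)(C)C(C)(C)O2)ccc(O[Si](C(C)C)(C(C)C)C(C)C)c1Br
F3 | step 10 | 3-{2-methoxy-3-[(E)-3-methylbut-1-en-1-yl]-4-(triisopropylsilyloxy)phenyl}-5-[(2-methylbut-3-yn-2-yl)oxy]-7-(triisopropylsilyloxy)-4H-chromen-4-one | COc1c(/C=C/C(C)C)c(O[Si](C(C)C)(C(C)C)C(C)C)ccc1C1=COc2cc(O[Si](C(C)C)(C(C)C)C(C)C)cc(OC(C)(C)C#C)c2C1=O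
F4 | step 12 | allyl 5-(tert-butyldimethylsilyloxy)-3-{2-methoxy-3-[(E)-3-methylbut-1-en-1-yl]-4-(triisopropylsilyloxy)phenyl}-6-(3-methylbut-2-en-1-yl)-7-(triisopropylsilyloxy)-2H-chromen-4-yl carbonate | C=CCOC(=O)OC1=C(c2ccc(O[Si](C(C)C)(C(C)C)C(C)C)c(/C=C/C(C)C)c2OC)COc2cc(O[Si](C(C)C)(C(C)C)C(C)C)c(CC=C(C)C)c(O[Si](C)(C)C(C)(C)C)c21
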